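The reading comes at 80 s, which is also the mean residence time of the tank, and I want to choose one set-up for the next run before spending any substrate.

    reagent + free catalyst ⇌ catalyst intermediate A (K1 = 420 M⁻¹, k1 = 3900 M⁻¹ s⁻¹)
    substrate + catalyst intermediate A → catalyst intermediate B (k2 = 39000 M⁻¹ s⁻¹)
    catalyst intermediate B ⇌ free catalyst + product (K3 = 0.029 M, k3 = 32 s⁻¹)
    2 reagent → homo dimer (k4 = 2.2 M⁻¹ s⁻¹)
    free catalyst → spent catalyst (k5 = 0.013 s⁻¹)

| flask | substrate | reagent | free catalyst | remark | time |
|---|---|---|---|---|---|
| elm | 0.0010 M | 1.80 mM | 8.9 µM | one stirred flow tank at steady state, fed with the mixture as stated, mean residence time 80 s |  |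
| larch | 0.0010 M (fed, over 40.0 s) | 1.80 mM | 8.9 µM | a stirred flask in which substrate is dosed at a steady rate over 40.0 s without added volume, worked up at 80 s | 80 s |
| ash | 0.0010 M | 1.80 mM | 8.9 µM | everything together in a closed stirred flask, run for 80 s | 80 s |
| birch | 0.0010 M | 1.80 mM (fed, over 40.0 s) | 8.9 µM | a stirred flask in which reagent is dosed at a steady rate over 40.0 s without added volume, worked up at 80 s | 80 s |

- the set-up with the highest amount of product at the outlet or at the end, in percent of the substrate put in ("none" if the first two lie within 2 percentage points) (elm / larch / ash / birch / none)
- amount of product at the outlet or at the end, in percent of the substrate put in, elm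
- amount of product at the outlet or at the end, in percent of the substrate put in, larch
- amount of product at the outlet or at the end, in percent of the substrate put in, ash
- amount of product at the outlet or at the end, in percent of the substrate put in, birch

- a doubled species enters its step squared and goes two at a time
- the stated concentrations are those of everything mixed, before any reaction; amounts are the same in each set-up
- the feed brings no volume worth counting
- run time (larch): 80 s

A free catalyst has two exits: it enters the cycle, or it goes to spent catalyst at 0.013 s⁻¹. It enters the cycle at k1[reagent], and catalyst intermediate A then either goes on at k2[substrate] or falls back at 9.29 s⁻¹. These two paths are equal at a crossing substrate level, Sx = 0.238 mM. The full charge of substrate stands above Sx, so step 1 is the rate-limiting step at the start. Catalyst intermediate B leaves at 32 s⁻¹, faster than reagent binds at the charge, so I leave that step out of this estimate.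

I carry one number, the turnover yield T, which is the product made per catalyst lost: T = (k1[reagent]/k5)·[substrate]/([substrate] + Sx). At the full charge, T is 436, while the substrate asks for 112 turnovers per catalyst, fewer than T offers.

Dosing holds one partner down. With substrate at half its charge, as a mid-dose state in larch, T is 366. With reagent at half its charge in birch, T is 218. For the tank elm I guess both at half, which gives 183. So I charge ash. This reckoning ranks the set-ups and gives no percentages.

The forecast also picks ash, on these grounds: “dosing either partner wastes catalyst lifetime”.

| set-up | forecast | simulation |
|---|---|---|
| elm | 64% | 64.4% |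
| larch | 80% | 79.2% |
| ash | 90% | 90.9% |
| birch | 79% | 78.6% |

The simulation puts ash first. In ash, the product at the end stands at 90.9%, which is 102 turnovers per charged catalyst, about a quarter of the T at the charge. In the tank elm, [reagent] stands at 8.82 × 10⁻⁴ M and [substrate] at 3.56 × 10⁻⁴ M, so T is 158, lower than at the ash charge. A free catalyst in elm cycles at 2.06 s⁻¹, faster than it dies at 0.013 s⁻¹, and with 64.4% product that reckons to 4.06 µM spent catalyst at the elm outlet, about half of the 8.9 µM fed.

The rate constants come from no measurement; the rest is arithmetic.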